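The dienone ring is numbered C1 (carbonyl), C2 (allyl-bearing), C3 (CH), C4 (quaternary, OMe), C5 (C–OMe), C6 (CH) and is disconnected at C3–C4. The key step exploits that C4 is the γ-carbon of the vinylogous ester O=C1–C6=C5(OMe) and C3 the β-carbon of the enone O=C1–C2=C3, both conjugated to the one carbonyl C1. Deprotonating an open-chain β-chlorovinyl ketone at C4 gives a cross-conjugated trienolate whose termini C3 and C4 join by 6π-electrocyclisation; chloride loss then gives the target directly, a chiral ammonium counter-ion selecting the face of C4. The precursor is an acyclic α′-(chloromethylene) β-methoxy enone assembled from five simple building blocks.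

Key step: step 8

Remark: locants C1–C6 in the text are the ring positions defined above, also for open-chain precursors (chain names carry their own locants). Compounds 6–13 are racemic at the future C4, which is planarised in step 8. The C5=C6 and C2=C3 geometries of 10, 12 and 13 are drawn as the expected isomers and are erased in step 8.

Step 1
Reactants: 1 3,4-dimethoxybenzaldehyde; 2 propanal
Product: 4 (2E)-3-(3,4-dimethoxyphenyl)-2-methylprop-2-enal, via aldol adduct 3 (not isolated)
Conditions: NaOH (aq), MeOH, 0 °C to rt, slow addition of 2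
Reagents that add atoms: none
Why: Crossed aldol condensation (Claisen–Schmidt) in which only propanal can enolise, and E1cB dehydration of aldol 3 gives the conjugated enal with the aryl group trans to the formyl group.

Step 2
Reactants: 4 (2E)-3-(3,4-dimethoxyphenyl)-2-methylprop-2-enal; 5 ethynylmagnesium bromide
Product: 6 (1E)-1-(3,4-dimethoxyphenyl)-2-methylpent-1-en-4-yn-3-ol (racemic)
Conditions: THF, −20 to 0 °C; aqueous work-up
Reagents that add atoms: none
Why: Grignard 1,2-addition of the hard alkynyl nucleophile to the enal carbonyl, the new carbinol centre being formed without control because it later becomes the planar trienolate terminus C4.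

Step 3
Reactants: 6 (1E)-1-(3,4-dimethoxyphenyl)-2-methylpent-1-en-4-yn-3-ol
Product: 7 4-[(1E)-3-methoxy-2-methylpent-1-en-4-yn-1-yl]-1,2-dimethoxybenzene (racemic)
Conditions: NaH (1.1 equiv), MeI, THF, 0 °C to rt
Reagents that add atoms: iodomethane, CI
Why: Williamson ether synthesis, in which the alkoxide (O–H far more acidic than the alkyne C–H) is methylated at oxygen and the stereocentre is not touched.

Step 4
Reactants: 7 4-[(1E)-3-methoxy-2-methylpent-1-en-4-yn-1-yl]-1,2-dimethoxybenzene; 8 pent-4-enoyl chloride
Product: 9 (1E)-1-(3,4-dimethoxyphenyl)-3-methoxy-2-methyldeca-1,9-dien-4-yn-6-one (racemic)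
Conditions: PdCl2(PPh3)2 (2 mol%), CuI (4 mol%), Et3N (1.2 equiv), THF, rt
Reagents that add atoms: none
Why: Acyl Sonogashira coupling, in which the copper acetylide transmetalates to the acylpalladium chloride formed by oxidative addition of 8 to zerovalent palladium and reductive elimination gives the ynone under mildly basic conditions that the allylic propargylic ether tolerates.

Step 5
Reactants: 9 (1E)-1-(3,4-dimethoxyphenyl)-3-methoxy-2-methyldeca-1,9-dien-4-yn-6-one
Product: 10 (1E,4E)-1-(3,4-dimethoxyphenyl)-3,4-dimethoxy-2-methyldeca-1,4,9-trien-6-one (racemic)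
Conditions: NaOMe (0.2 equiv), MeOH, 0 °C to rt
Reagents that add atoms: methanol, CO
Why: Oxa-Michael addition of methoxide to the β-carbon of the ynone (or of the allenone formed by prototropy, which gives the same product) places the methoxy group on C5 and equilibrates to the more stable (E)-β-methoxy enone.

Step 6
Reactants: 10 (1E,4E)-1-(3,4-dimethoxyphenyl)-3,4-dimethoxy-2-methyldeca-1,4,9-trien-6-one; 11 methyl formate
Product: 12 (1E,4E)-1-(3,4-dimethoxyphenyl)-7-(hydroxymethylidene)-3,4-dimethoxy-2-methyldeca-1,4,9-trien-6-one (enol form of the β-keto aldehyde, racemic)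
Conditions: NaH (1.2 equiv), MeOH (cat.), THF, 0 °C to rt; then AcOH (1.2 equiv)
Reagents that add atoms: none
Why: Claisen formylation under equilibrating methoxide conditions, in which only acylation at the α′-methylene carbon C2 leads to a stabilised 1,3-dicarbonyl anion, so the one-carbon unit (future C3) is fixed there while attack at the tertiary γ-carbon is reversible.

Step 7
Reactants: 12 (1E,4E)-1-(3,4-dimethoxyphenyl)-7-(hydroxymethylidene)-3,4-dimethoxy-2-methyldeca-1,4,9-trien-6-one
Product: 13 (1E,4E,7E)-7-(chloromethylidene)-1-(3,4-dimethoxyphenyl)-3,4-dimethoxy-2-methyldeca-1,4,9-trien-6-one (racemic)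
Conditions: Ph3PCl2 (1.2 equiv), Et3N (1.5 equiv), CH2Cl2, 0 °C
Reagents that add atoms: dichlorotriphenylphosphorane, ClP(Cl)(c1ccccc1)(c1ccccc1)c1ccccc1
Why: Appel-type deoxychlorination of the enolised β-keto aldehyde through an enol oxyphosphonium salt and chloride addition–elimination at the formyl-derived carbon, buffered by amine so that the acid-labile allylic methyl ether survives.

Step 8
Reactants: 13 (1E,4E,7E)-7-(chloromethylidene)-1-(3,4-dimethoxyphenyl)-3,4-dimethoxy-2-methyldeca-1,4,9-trien-6-one
Product: 15 (4S)-4-[(1E)-1-(3,4-dimethoxyphenyl)prop-1-en-2-yl]-4,5-dimethoxy-2-(prop-2-en-1-yl)cyclohexa-2,5-dien-1-one, via chloro enolate 14 (not isolated)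
Conditions: O-allyl-N-(9-anthracenylmethyl)cinchonidinium or -cinchoninium bromide (10 mol%, whichever salt leads to the (4S) product), CsOH·H2O (3 equiv), toluene/CH2Cl2 (7:3), −50 °C
Reagents that add atoms: none
Why: Proposed new method: interfacial deprotonation at C4 (γ to C1=O through C6=C5 and allylic to the styrene) gives the cross-conjugated trienolate C3=C2–C1(O−)=C6–C5=C4, whose termini bond in a thermal disrotatory 6π-electrocyclisation (formally a 6-endo-trig intramolecular nucleophilic vinylic substitution at C3), and E1cB loss of chloride from ring enolate 14 restores C2=C3 and releases the dienone. The closest known reaction types are the phase-transfer-catalysed enantioselective vinylic substitution of β-chloro enones by 1,3-dicarbonyl enolates, the cinchona-ammonium-controlled 6π-electrocyclisation of delocalised anions and the oxyanion-accelerated electrocyclisation of hexatrienes; none has been shown for a vinylogous-ester γ-carbanion closing onto the enone arm of its own carbonyl. The only ring formed is the six-membered carbocycle, closed by the single bond C3–C4. The sole stereocentre C4 is controlled by the chiral ammonium cation, which pairs with the enolate oxygen and blocks one face of the U-shaped, helically folded trienolate; of the two pseudoenantiomeric salts, the one that delivers the (S)-product is taken. The step needs C4-to-C3 closure to beat hydroxide attack at C3 and the reversible, unproductive closures through C6 (four-membered) or from the benzylic terminus onto C1; low temperature, solid base and the fact that only the C3–C4 mode ends in irreversible chloride loss secure this, while reversible proton transfer lets the dienolate geometry needed for closure be reached.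

Compound list
1 | 3,4-dimethoxybenzaldehyde | COc1ccc(C=O)cc1OC | starting material
2 | propanal | CCC=O | starting material
3 | 3-(3,4-dimethoxyphenyl)-3-hydroxy-2-methylpropanal (aldol adduct, diastereomer mixture, not isolated) | COc1ccc(C(O)C(C)C=O)cc1OC | intermediate
4 | (2E)-3-(3,4-dimethoxyphenyl)-2-methylprop-2-enal | COc1ccc(/C=C(\C)C=O)cc1OC | intermediate
5 | ethynylmagnesium bromide | C#C[Mg]Br | starting material
6 | (1E)-1-(3,4-dimethoxyphenyl)-2-methylpent-1-en-4-yn-3-ol (racemic) | COc1ccc(/C=C(\C)C(O)C#C)cc1OC | intermediate
7 | 4-[(1E)-3-methoxy-2-methylpent-1-en-4-yn-1-yl]-1,2-dimethoxybenzene (racemic) | COc1ccc(/C=C(\C)C(OC)C#C)cc1OC | intermediate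
8 | pent-4-enoyl chloride | C=CCCC(Cl)=O | starting material
9 | (1E)-1-(3,4-dimethoxyphenyl)-3-methoxy-2-methyldeca-1,9-dien-4-yn-6-one (racemic) | COc1ccc(/C=C(\C)C(OC)C#CC(=O)CCC=C)cc1OC | intermediate
10 | (1E,4E)-1-(3,4-dimethoxyphenyl)-3,4-dimethoxy-2-methyldeca-1,4,9-trien-6-one (racemic) | COc1ccc(/C=C(\C)C(OC)/C(OC)=C\C(=O)CCC=C)cc1OC | intermediate
11 | methyl formate | O=COC | starting material
12 | (1E,4E)-1-(3,4-dimethoxyphenyl)-7-(hydroxymethylidene)-3,4-dimethoxy-2-methyldeca-1,4,9-trien-6-one (enol form, racemic) | COc1ccc(/C=C(\C)C(OC)/C(OC)=C\C(=O)C(=CO)CC=C)cc1OC | intermediate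
13 | (1E,4E,7E)-7-(chloromethylidene)-1-(3,4-dimethoxyphenyl)-3,4-dimethoxy-2-methyldeca-1,4,9-trien-6-one (racemic) | COc1ccc(/C=C(\C)C(OC)/C(OC)=C\C(=O)/C(CC=C)=C/Cl)cc1OC | intermediate
14 | (4S)-3-chloro-4-[(1E)-1-(3,4-dimethoxyphenyl)prop-1-en-2-yl]-4,5-dimethoxy-2-(prop-2-en-1-yl)cyclohexa-1,5-dien-1-olate (ring enolate, C3 configuration not assigned, not isolated) | C=CCC1=C([O-])C=C(OC)[C@@](OC)(/C(C)=C/c2ccc(OC)c(OC)c2)C1Cl | intermediate
15 | (4S)-4-[(1E)-1-(3,4-dimethoxyphenyl)prop-1-en-2-yl]-4,5-dimethoxy-2-(prop-2-en-1-yl)cyclohexa-2,5-dien-1-one | C=CCC1=C[C@](OC)(/C(C)=C/c2ccc(OC)c(OC)c2)C(OC)=CC1=O | target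

Total step count: 8. Longest linear sequence: 8 steps (1 to 15 through steps 1–8).

Steps most likely to fail

Step 8 (Proposed new method). What may go wrong: weak facial discrimination within the ammonium–trienolate ion pair, giving low enantiomeric purity, or hydroxide attacking C3 faster than C4 is deprotonated. Fallback, by known chemistry (base-mediated intramolecular nucleophilic vinylic substitution of a β-chloro enone, then chromatographic separation of enantiomers): setting out from 13, potassium tert-butoxide in THF at −78 to −20 °C should close the ring without chiral control to the racemic dienone F1. Preparative supercritical-fluid chromatography on an amylose tris(3,5-dimethylphenylcarbamate) phase then removes the (R)-enantiomer F2 and returns to the route at 15.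

Step 7. What may go wrong: ionisation of the doubly allylic methyl ether by adventitious HCl, or chloride delivery to the ketone-derived carbon instead of the formyl-derived one. Fallback: setting out from 12, sulfonylation (TsCl, Et3N, cat. DMAP, CH2Cl2, −20 °C) at the less hindered formyl-derived enol oxygen should give the enol tosylate F3 without breaking any C–O bond. F3 then takes the place of 13 under the conditions of step 8, with tosylate as the leaving group, and the route is rejoined at 15.

Step 4. What may go wrong: dehydrohalogenation of the acid chloride to a ketene by the amine, and amine-induced propargyl–allenyl isomerisation of the coupled product. Fallback: setting out from 7, lithiation (n-BuLi, THF, −78 °C) and addition to pent-4-enal should give the propargylic alcohol F4 (diastereomer mixture). Oxidation of F4 with MnO2 in CH2Cl2 then rejoins the route at 9.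

Further compounds
F1 | step 8 | racemic 4-[(1E)-1-(3,4-dimethoxyphenyl)prop-1-en-2-yl]-4,5-dimethoxy-2-(prop-2-en-1-yl)cyclohexa-2,5-dien-1-one | C=CCC1=CC(OC)(/C(C)=C/c2ccc(OC)c(OC)c2)C(OC)=CC1=O
F2 | step 8 | (4R)-4-[(1E)-1-(3,4-dimethoxyphenyl)prop-1-en-2-yl]-4,5-dimethoxy-2-(prop-2-en-1-yl)cyclohexa-2,5-dien-1-one | C=CCC1=C[C@@](OC)(/C(C)=C/c2ccc(OC)c(OC)c2)C(OC)=CC1=O
F3 | step 7 | (1E,4E,7E)-1-(3,4-dimethoxyphenyl)-3,4-dimethoxy-2-methyl-7-[(4-methylbenzenesulfonyloxy)methylidene]deca-1,4,9-trien-6-one (racemic) | COc1ccc(/C=C(\C)C(OC)/C(OC)=C\C(=O)/C(CC=C)=C/OS(=O)(=O)c2ccc(C)cc2)cc1OC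
F4 | step 4 | (1E)-1-(3,4-dimethoxyphenyl)-3-methoxy-2-methyldeca-1,9-dien-4-yn-6-ol (diastereomer mixture) | COc1ccc(/C=C(\C)C(OC)C#CC(O)CCC=C)cc1OC
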